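The route rests on the C9–C11 bond, cut so that C9 of ring B, the allylic carbon between the C7=C8 double bond and quaternary C10, appears as the carbonyl carbon of a sclareol-derived C14 enone (11-nordrim-7-en-9-one). In one operation a homoallylic alkyllithium carrying C11–C16 and the glyceraldehyde-derived (14S)-dioxolane adds to this C9 ketone from the α face, away from the C10 methyl, and the alkoxide is trapped as a tertiary allylic carbonate. Palladium-catalysed formate hydrogenolysis then delivers hydride to C9 from the α face with inversion, giving the 9β side chain and retaining the C7=C8 alkene; acetonide cleavage and acetylation finish.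

Key step: step 9

Remark: positions follow labdane numbering (C17 is the methyl on C8, C20 the methyl on C10; nordrimane names use drimane numbering, identical for C1–C11); α is the face opposite the C10 methyl. Aldehyde 8 is taken as the commercial material, freshly distilled.

Step 1
Reactants: 1 (−)-sclareol
Product: 2 8α-hydroxy-14,15-dinorlabdan-13-one
Conditions: OsO4 (2 mol%), NaIO4 (3.5 equiv), THF/H2O, rt to 45 °C
Reagents that add atoms: none
Why: Lemieux–Johnson oxidation: dihydroxylation of the vinyl group gives a 13,14,15-triol whose two C–C bonds are cleaved by periodate (glycol cleavage) to leave the C13 methyl ketone, and no stereocentre of the decalin is touched.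

Step 2
Reactants: 2 8α-hydroxy-14,15-dinorlabdan-13-one
Product: 3 drim-9(11)-en-8α-ol
Conditions: hν (medium-pressure Hg lamp, quartz), hexane, rt, Ar
Reagents that add atoms: none
Why: Norrish type 2 fragmentation: the excited C13 ketone abstracts the tertiary γ-hydrogen at C9 and the resulting 1,4-biradical cleaves the C11–C12 bond to give acetone enol and the exocyclic C9=C11 alkene, with C5, C8 and C10 untouched.

Step 3
Reactants: 3 drim-9(11)-en-8α-ol
Product: 5 8α-hydroxy-11-nordriman-9-one, via secondary ozonide 4 (not isolated)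
Conditions: O3, CH2Cl2, −78 °C; then Me2S, −78 °C to rt
Reagents that add atoms: ozone, [O-][O+]=O
Why: Ozonolysis by the Criegee mechanism with reductive work-up cleaves the 1,1-disubstituted alkene, removing C11 as formaldehyde and leaving the C9 ketone next to the unchanged tertiary C8 carbinol.

Step 4
Reactants: 5 8α-hydroxy-11-nordriman-9-one
Product: 6 11-nordrim-8(12)-en-9-one, (4aS,8aS)-5,5,8a-trimethyl-2-methylideneoctahydronaphthalen-1(2H)-one
Conditions: SOCl2, pyridine, CH2Cl2, −40 °C to 0 °C
Reagents that add atoms: none
Why: Chlorosulfite formation and base-induced E2 elimination: the equatorial 8α-oxygen has no antiperiplanar ring hydrogen, so a methyl hydrogen should be lost to give mainly the exocyclic enone, and any endocyclic isomer formed alongside is already the product of step 5.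

Step 5
Reactants: 6 11-nordrim-8(12)-en-9-one
Product: 7 11-nordrim-7-en-9-one, (4aS,8aS)-2,5,5,8a-tetramethyl-4a,5,6,7,8,8a-hexahydronaphthalen-1(4H)-one
Conditions: RhCl3·3H2O (5 mol%), EtOH, 80 °C
Reagents that add atoms: none
Why: Rhodium hydride addition–elimination (transition-metal-catalysed alkene isomerisation) should move the exocyclic double bond into ring B to the more stable trisubstituted conjugated enone, while C5 and C10 cannot epimerise.

Step 6
Reactants: 8 (R)-2,2-dimethyl-1,3-dioxolane-4-carbaldehyde
Product: 9 (S)-4-ethynyl-2,2-dimethyl-1,3-dioxolane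
Conditions: dimethyl (1-diazo-2-oxopropyl)phosphonate, K2CO3, MeOH, 0 °C to rt
Reagents that add atoms: Ohira–Bestmann reagent, COP(=O)(OC)C(=[N+]=[N-])C(C)=O
Why: Seyferth–Gilbert homologation in its Ohira–Bestmann form (diazomethylphosphonate anion made in situ, Horner–Wadsworth–Emmons-type addition, loss of N2 and 1,2-hydride shift of the alkylidene carbene) under a carbonate base mild enough to preserve the α-alkoxy stereocentre, whose descriptor changes from R to S by priority only.

Step 7
Reactants: 9 (S)-4-ethynyl-2,2-dimethyl-1,3-dioxolane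
Product: 10 (S)-4-(buta-1,3-dien-2-yl)-2,2-dimethyl-1,3-dioxolane
Conditions: ethylene (1 atm), second-generation Grubbs catalyst (H2IMes)(PCy3)Cl2Ru=CHPh (5 mol%), CH2Cl2, rt to 40 °C
Reagents that add atoms: ethylene, C=C
Why: Cross enyne metathesis with ethylene: the ruthenium methylidene adds to the terminal alkyne and the vinyl carbene is turned over by ethylene to give the 2-substituted 1,3-butadiene, without touching the adjacent stereocentre.

Step 8
Reactants: 10 (S)-4-(buta-1,3-dien-2-yl)-2,2-dimethyl-1,3-dioxolane
Product: 12 (S)-4-(4-iodobut-1-en-2-yl)-2,2-dimethyl-1,3-dioxolane, via disiamylalkylborane 11 (not isolated)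
Conditions: Sia2BH (from BH3·THF and 2-methylbut-2-ene, 1.05 equiv), THF, 0 °C; then I2, NaOMe, MeOH, 0 °C to rt
Reagents that add atoms: iodine, II
Why: Anti-Markovnikov hydroboration with the bulky dialkylborane should take the monosubstituted vinyl terminus (C11) rather than the more hindered 1,1-disubstituted alkene, as in known monohydroborations of 2-substituted butadienes, and base-induced iodinolysis of the primary C–B bond then gives the iodide; no stereocentre is formed.

Step 9
Reactants: 12 (S)-4-(4-iodobut-1-en-2-yl)-2,2-dimethyl-1,3-dioxolane; 7 11-nordrim-7-en-9-one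
Product: 15 (14S)-14,15-isopropylidenedioxylabda-7,13(16)-dien-9-yl methyl carbonate with the C9–O bond β and the C9–C11 bond α, via alkyllithium 13 (not isolated), via lithium alkoxide 14 (not isolated)
Conditions: t-BuLi (2.1 equiv), Et2O/pentane, −78 °C; then 7, −78 °C to −20 °C; then ClCO2Me, −78 °C to rt
Reagents that add atoms: methyl chloroformate, COC(Cl)=O
Why: Iodine–lithium exchange gives the primary alkyllithium 13, which adds 1,2 to the C9 carbonyl of enone 7, and the lithium alkoxide 14 is acylated in the same flask. The closest known reaction type is the addition of alkyllithiums to 2,6,6-trimethylcyclohex-2-enone-type enones with in situ chloroformate trapping of the tertiary alkoxide. No ring is closed. The new stereocentre C9 is controlled by the pseudoaxial C10 methyl, which blocks the β face, so the nucleophile should enter from the α face and the oxygen should end up β. The step needs 1,2- over 1,4-addition and addition over γ-deprotonation at C6: the hard organolithium in ether prefers the carbonyl carbon over C7, there is no α-hydrogen (C10 is quaternary, C8 is sp2), and the low temperature should hold back dienolate formation. The C9–O configuration fixed here is what step 10 translates into the C9–H configuration.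

Step 10
Reactants: 15 the tertiary allylic methyl carbonate
Product: 16 (14S)-14,15-O-isopropylidenelabda-7,13(16)-diene-14,15-diol (5S,9S,10S)
Conditions: Pd(OAc)2 (5 mol%), n-Bu3P (20 mol%), HCO2H, Et3N, THF, 40 °C
Reagents that add atoms: none
Why: Tsuji formate hydrogenolysis: zerovalent palladium formed in situ ionises the 9β carbonate with inversion to an α-face π-allyl complex spanning C7–C8–C9, decarboxylation of the formate ligand gives a palladium hydride, and hydride passes from the metal to the more substituted terminus C9 on the α face, which sets 9α-H (side chain β) and leaves the less substituted C7=C8 alkene, the side-chain acetal being no leaving group for palladium.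

Step 11
Reactants: 16 (14S)-14,15-O-isopropylidenelabda-7,13(16)-diene-14,15-diol
Product: 17 (14S)-labda-7,13(16)-diene-14,15-diol
Conditions: AcOH/H2O (4:1), 40 °C
Reagents that add atoms: none
Why: Acid-catalysed acetal hydrolysis under conditions too mild to protonate the alkenes or ionise the allylic C14–O bond, so C14 keeps its S configuration.

Step 12
Reactants: 17 (14S)-labda-7,13(16)-diene-14,15-diol
Product: 18 (14S)-labda-7,13(16)-diene-14,15-diyl diacetate (5S,9S,10S), the target
Conditions: Ac2O, pyridine, DMAP (cat.), CH2Cl2, 0 °C to rt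
Reagents that add atoms: acetic anhydride, CC(=O)OC(C)=O
Why: DMAP-catalysed acylation (nucleophilic catalysis) of the primary and the secondary allylic hydroxyl groups at oxygen only, so no stereocentre is affected.

Compound list

1 | (−)-sclareol, (13R)-labd-14-ene-8α,13-diol | C=C[C@](C)(O)CC[C@H]1[C@](C)(O)CC[C@H]2C(C)(C)CCC[C@]12C | starting material
2 | 8α-hydroxy-14,15-dinorlabdan-13-one | CC(=O)CC[C@H]1[C@](C)(O)CC[C@H]2C(C)(C)CCC[C@]12C | intermediate
3 | drim-9(11)-en-8α-ol | C=C1[C@](C)(O)CC[C@H]2C(C)(C)CCC[C@]12C | intermediate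
4 | secondary ozonide of 3 (spiro-1,2,4-trioxolane at C9, configuration at the spiro carbon undefined; not isolated) | C1OC2(OO1)[C@](C)(O)CC[C@H]3C(C)(C)CCC[C@]23C | intermediate
5 | 8α-hydroxy-11-nordriman-9-one | O=C1[C@](C)(O)CC[C@H]2C(C)(C)CCC[C@]12C | intermediate
6 | 11-nordrim-8(12)-en-9-one, (4aS,8aS)-5,5,8a-trimethyl-2-methylideneoctahydronaphthalen-1(2H)-one | O=C1C(=C)CC[C@H]2C(C)(C)CCC[C@]12C | intermediate
7 | 11-nordrim-7-en-9-one, (4aS,8aS)-2,5,5,8a-tetramethyl-4a,5,6,7,8,8a-hexahydronaphthalen-1(4H)-one | O=C1C(C)=CC[C@H]2C(C)(C)CCC[C@]12C | intermediate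
8 | (R)-2,2-dimethyl-1,3-dioxolane-4-carbaldehyde | O=C[C@H]1COC(C)(C)O1 | starting material
9 | (S)-4-ethynyl-2,2-dimethyl-1,3-dioxolane | C#C[C@H]1COC(C)(C)O1 | intermediate
10 | (S)-4-(buta-1,3-dien-2-yl)-2,2-dimethyl-1,3-dioxolane | C=CC(=C)[C@H]1COC(C)(C)O1 | intermediate
11 | {3-[(4S)-2,2-dimethyl-1,3-dioxolan-4-yl]but-3-en-1-yl}bis(3-methylbutan-2-yl)borane (siamyl stereocentres undefined; not isolated) | CC(C)C(C)B(CCC(=C)[C@H]1COC(C)(C)O1)C(C)C(C)C | intermediate
12 | (S)-4-(4-iodobut-1-en-2-yl)-2,2-dimethyl-1,3-dioxolane | ICCC(=C)[C@H]1COC(C)(C)O1 | intermediate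
13 | {3-[(4S)-2,2-dimethyl-1,3-dioxolan-4-yl]but-3-en-1-yl}lithium (not isolated) | [Li]CCC(=C)[C@H]1COC(C)(C)O1 | intermediate
14 | lithium alkoxide of (14S)-14,15-isopropylidenedioxylabda-7,13(16)-dien-9-ol, C9–O β, C9–C11 α (not isolated) | [Li]O[C@@]1(CCC(=C)[C@H]3COC(C)(C)O3)C(C)=CC[C@H]2C(C)(C)CCC[C@]12C | intermediate
15 | (14S)-14,15-isopropylidenedioxylabda-7,13(16)-dien-9-yl methyl carbonate, C9–O β, C9–C11 α | COC(=O)O[C@@]1(CCC(=C)[C@H]3COC(C)(C)O3)C(C)=CC[C@H]2C(C)(C)CCC[C@]12C | intermediate
16 | (14S)-14,15-O-isopropylidenelabda-7,13(16)-diene-14,15-diol (5S,9S,10S) | C=C(CC[C@H]1C(C)=CC[C@H]2C(C)(C)CCC[C@]12C)[C@H]3COC(C)(C)O3 | intermediate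
17 | (14S)-labda-7,13(16)-diene-14,15-diol | C=C(CC[C@H]1C(C)=CC[C@H]2C(C)(C)CCC[C@]12C)[C@@H](CO)O | intermediate
18 | (14S)-labda-7,13(16)-diene-14,15-diyl diacetate (5S,9S,10S) | C=C(CC[C@H]1C(C)=CC[C@H]2C(C)(C)CCC[C@]12C)[C@@H](COC(C)=O)OC(C)=O | target

Total step count: 12. Longest linear sequence: 9 steps (steps 1–5 and 9–12).

Steps most likely to fail

1. Step 10. What may go wrong: hydride delivery to C7 instead of C9 (giving the tetrasubstituted 8-ene), β-hydride elimination from the π-allyl complex to ring dienes, or slow ionisation because the 9β C–O bond is pseudoequatorial. The fallback replaces the palladium hydride by a sigmatropic hydrogen transfer. It sets out from lithium alkoxide 14, which is quenched with aqueous NH4Cl instead of methyl chloroformate to give the tertiary allylic alcohol F1. Oxidative 1,3-transposition with pyridinium chlorochromate (C5H5NH)[CrO3Cl] (NaOAc buffer, CH2Cl2) should give the 7-oxo-8-ene F2. Luche reduction (NaBH4, CeCl3·7H2O, MeOH, −20 °C) should give the 7β-allylic alcohol F3 by axial hydride attack on the α face. Mitsunobu displacement with 2-nitrobenzenesulfonylhydrazide (PPh3, DEAD, THF, −30 °C) should give with inversion the 7α N-sulfonylhydrazine F4, which on warming loses sulfinic acid to the 7α allylic diazene F5. Its retro-ene loss of N2 passes hydrogen suprafacially to C9 on the α face and shifts the alkene to C7=C8, which returns to the route at 16.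

2. Step 9. What may go wrong: γ-deprotonation of enone 7 at C6 by the basic alkyllithium, poor conversion at the hindered carbonyl, or failure of the hindered tertiary alkoxide to acylate. The fallback makes the same C9–C11 bond by cross-coupling and sets out from enone 7 and borane 11. KN(SiMe3)2 (THF, −78 °C) turns 7 by deliberate γ-deprotonation into the potassium dienolate F6, which PhNTf2 traps as the dienyl triflate F7. B-alkyl Suzuki–Miyaura coupling of F7 with borane 11 (PdCl2(dppf), K3PO4, THF/DMF/H2O, 60 °C) should give the ring-B 6,8-diene F8. 1,4-Hydrogenation of this s-cis homoannular diene with (η6-naphthalene)Cr(CO)3 under H2 (THF, 45 °C) should add hydrogen to C6 and C9 from the α face and leave the C7=C8 alkene, which returns to the route at 16.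

3. Step 8. What may go wrong: over-hydroboration of the remaining alkene, or attack of electrophilic iodine on the 1,1-disubstituted alkene during iodinolysis of the C–B bond. The fallback installs iodine by nucleophilic displacement instead and sets out from borane 11. Oxidation with NaOH/H2O2 gives the homoallylic alcohol F9, which can be purified from regioisomers, and an Appel reaction (PPh3, I2, imidazole, CH2Cl2, 0 °C) converts it by SN2 displacement into iodide 12, where the route is rejoined.

Further compounds

F1 | step 10 | (14S)-14,15-isopropylidenedioxylabda-7,13(16)-dien-9-ol, C9–OH β, C9–C11 α | O[C@@]1(CCC(=C)[C@H]3COC(C)(C)O3)C(C)=CC[C@H]2C(C)(C)CCC[C@]12C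
F2 | step 10 | (14S)-14,15-isopropylidenedioxylabda-8,13(16)-dien-7-one | C=C(CCC1=C(C)C(=O)C[C@H]2C(C)(C)CCC[C@]12C)[C@H]3COC(C)(C)O3
F3 | step 10 | (14S)-14,15-isopropylidenedioxylabda-8,13(16)-dien-7β-ol | C=C(CCC1=C(C)[C@@H](O)C[C@H]2C(C)(C)CCC[C@]12C)[C@H]3COC(C)(C)O3
F4 | step 10 | 7α-[N-(2-nitrobenzenesulfonyl)hydrazinyl] derivative of the 8,13(16)-diene acetonide (not isolated) | C=C(CCC1=C(C)[C@H](N(N)S(=O)(=O)c4ccccc4[N+](=O)[O-])C[C@H]2C(C)(C)CCC[C@]12C)[C@H]3COC(C)(C)O3
F5 | step 10 | 7α-diazenyl derivative of the 8,13(16)-diene acetonide (not isolated) | C=C(CCC1=C(C)[C@H](N=N)C[C@H]2C(C)(C)CCC[C@]12C)[C@H]3COC(C)(C)O3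
F6 | step 9 | potassium dienolate of 7, potassium (4aS,8aS)-2,5,5,8a-tetramethyl-4a,5,6,7,8,8a-hexahydronaphthalen-1-olate (not isolated) | [K+].[O-]C1=C(C)C=C[C@H]2C(C)(C)CCC[C@]12C
F7 | step 9 | (4aS,8aS)-2,5,5,8a-tetramethyl-4a,5,6,7,8,8a-hexahydronaphthalen-1-yl trifluoromethanesulfonate | O=S(=O)(OC1=C(C)C=C[C@H]2C(C)(C)CCC[C@]12C)C(F)(F)F
F8 | step 9 | (14S)-14,15-O-isopropylidenelabda-6,8,13(16)-triene-14,15-diol | C=C(CCC1=C(C)C=C[C@H]2C(C)(C)CCC[C@]12C)[C@H]3COC(C)(C)O3
F9 | step 8 | 3-[(4S)-2,2-dimethyl-1,3-dioxolan-4-yl]but-3-en-1-ol | OCCC(=C)[C@H]1COC(C)(C)O1
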